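**The fork.** A closed, stirred flask holds solid substrate that passes into solution as starting material. Each dissolved molecule then has two ways out: free catalyst carries it on to product, or protic impurity turns it into quenched substrate.

| setting | ash | north | south-east | east | south |
|---|---|---|---|---|---|
| solid substrate | 0.10 M | 0.10 M | 0.10 M | 0.10 M | 0.10 M |
| protic impurity | 0.10 M | 0.100 M | 0.100 M | 0.100 M | 0.100 M |
| free catalyst | 0.34 mM | 0.080 mM | 0.12 mM | 0.20 mM | 0.25 mM |
| remark | run made earlier |  |  |  |  |
| time |  | 80 min | 80 min | 80 min | 80 min |

ash run (percent of the solid substrate charged)

| time / min | product / % | solid substrate / % |
|---|---|---|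
| 12.0 | 35.3 | 56.4 |
| 25.0 | 78.9 | 8.9 |
| 30.0 | 92.9 | 0 |
| 50.0 | 94.1 | 0.3 |
| 60.0 | 92.9 | 0 |

(each reading ± 0.5 percentage points)

- what is said of product includes crystals
- solid substrate, crystals is a solid; its amount is given per volume of the solution
- steps under discussion: starting material + free catalyst -> catalyst intermediate A; catalyst intermediate A <-> catalyst intermediate B; catalyst intermediate B -> free catalyst + product; solid substrate <-> starting material; crystals <-> product; starting material + protic impurity -> quenched substrate
- at the start none of the solid substrate is in solution
- "hardly changes" means that all values lie within two and a half points (for a concentration: within two and a half percent of the largest)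
- no earlier run changes the charge of free catalyst; that part of a forecast is a guess

1. amount of product at the end, in percent of the solid substrate charged for north, south-east, east, south, in this order
2. the shape of the row from first to last (hardly changes / rises all the way / falls, then rises / falls all the way / rises, then falls)

**Even charge.** Ash levels off at a product fraction of 93.3%. I take the odds of product against quench to grow in proportion to the catalyst charge, with the impurity charge held at 0.100 M as in ash. That proportion is a guess, since no earlier run varies the catalyst. Ash then gives 0.0244 mM for the even charge, the catalyst charge at which a dissolved molecule has equal chances at the fork. The product fraction is catalyst charge over catalyst plus even charge, and catalyst over even charge is the selectivity factor of this fork.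

**My decision.** I reckon 76.6% for north, 83.1% for south-east, 89.1% for east and 91.1% for south. These are for finished flasks, so the decision is whether north needs a longer run. In ash the solid falls by 0.0363 min⁻¹ of its charge at first and 0.0365 min⁻¹ later. I read that steady pace as the solid's own crawl into solution, which would bring the whole charge in within 27.4 min. That reading is also a guess. I keep 80 min.

**The forecast.** It gives 62%, 83.5%, 89% and 91%, so it rises all the way. It parts from me at north, where it says “it is unfinished”.

**The flask.** The row gives 75.9%, 82.6%, 89.0% and 91.1%, and it rises all the way.

    starting material + free catalyst → catalyst intermediate A (k = 1860 M⁻¹ min⁻¹)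
    catalyst intermediate A ⇌ catalyst intermediate B (K = 33.0, k = 231 min⁻¹)
    catalyst intermediate B → free catalyst + product (k = 209 min⁻¹)
    solid substrate ⇌ starting material, rate k4*(cs4 - [starting material]) while solid is left; crystals form when [starting material] > cs4 (solubility = 0.0830 M, k = 0.0469 min⁻¹)
    crystals ⇌ product, rate k5*(cs5 - [product]) while solid is left; crystals form when [product] > cs5 (solubility = 2.80 mM, k = 4.32 min⁻¹)
    starting material + protic impurity → quenched substrate (k = 0.424 M⁻¹ min⁻¹)

North ends at 75.9%, and at 80.0 min north holds starting material at 0% and quenched substrate at 24.1% of the solid substrate charged. The even charge of 0.0244 mM gave 76.6% for this flask. Put to south-east, it gives 83.1%, and south-east stands at 82.6%.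

The runs were generated by integration on assumed constants, noise included.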